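The numbers were chosen freely; what happens was integrated by code.

Over 10 d at constant temperature, one flask turns electrophile and nucleophile into target while a held gas feeds in base.

electrophile 16 mM; nucleophile 15.2 mM; gas 2.6 mM (held); time 10 d

    nucleophile + target → over-reaction product A (k1 = 0.99 /M/h)
    acid set free + free base ⇌ salt of the base, settled at all times (K2 = 1.3 × 10⁶ /M)
    gas ⇌ free base, rate k3*(csat - [free base]) (k3 = 1.3 /h, csat = 2.6 mM)
    target → over-reaction product B (k4 = 9.2 × 10⁻⁶ /h)
    electrophile + nucleophile → acid set free + target (k5 = 59 /M/h)
    nucleophile + acid set free ⇌ protonated nucleophile, settled at all times (K6 = 810 /M)

* part of the electrophile that has reacted at 10 d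
* share of the unused nucleophile that is free and not bound as protonated nucleophile, at 10 d

The bench rule says the reagent charged in the smaller amount, here the nucleophile (the limiting reagent), is used one for one. That puts the electrophile reacted at 95.0%. Time looks ample. The electrophile's half-life as charged, 0.77 h, is shorter than the run, and the gas can deliver a nucleophile charge's worth of base in about 4.50 h, also shorter than the run.

But the nucleophile's balance has a second outlet: nucleophile charged equals free nucleophile plus protonated nucleophile plus electrophile used plus over-reaction product A formed. For the end of the run I assume the first two are negligible. Both steps take the same free nucleophile, so it cancels from their ratio. Product A therefore gains on target at 0.0168 (the selectivity factor) times target over electrophile. Summed as the electrophile falls, the loss is that factor times the natural log of charged over left, minus the part used.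

A first pass, with the rule's 5.00% left, loses 3.43%, so 8.43% is left. This toll, the part of the electrophile charge whose nucleophile goes to product A, then comes to 2.61%. The rule can stand only while the toll is far below the gap between the charges, and here it is half of that gap. So I drop the rule and commit to 92.4% reacted. Taking the salt as the nucleophile charge and free base at 2.6 mM, the two equilibria leave 99.6% of the unused nucleophile free.

The forecast gives 92.3% (91.5% to 93.2%) and 99.7% (99.5% to 99.8%), starting from “The nucleophile is the limiting reagent”. Its conversion and mine differ by 0.087 percentage points.

The flask gives 92.3% reacted and 99.6% free. At 10.0 d it holds over-reaction product A at 2.71% of the electrophile charged, and the toll reckoned from its conversion is 2.76%. For the neighbour flask with 9.1 mM of nucleophile, the toll from its charges is 0.457%. That neighbour flask reached 56.4% reacted and holds over-reaction product A at 0.445%.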